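## Retrosynthetic overview

1. Target 21 ⇐ aryl silyl ether 20 ⇐ triol 19 (oxidation of the C4 carbinol); 19 ⇐ hydroxy ketone 11 + the allylbarium reagent from chloride 17 (side-chain C–C bond and tertiary carbinol).
2. 11 ⇐ bicyclic enone 9 by β-borylation/oxidation (oxygen at the future C4 ketone carbon).
3. 9 ⇐ ynone 3 + 1,2-dimethylcyclopentene 4 by an amine-catalysed photochemical [2+2]/retro-Mannich/aldol-condensation cascade; both quaternary centres are set here.
4. Ring order: cyclopentane bought (in 4) → transient cyclobutane → six-membered enone, all in step 2.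
5. 3 ⇐ lactone 1 + ethynyl Grignard 2; 17 ⇐ phenol 12 + prenyl bromide 13 (ortho-prenylation/silylation, SeO2 oxidation, chlorination).

Assumption: the enantiomers of the amine in step 2 and of the ligand in step 3 are the ones that deliver the products as drawn; each is chosen by trial.

## Route

Step 1
Reactants: 1 5,5-dimethyloxolan-2-one; 2 ethynylmagnesium bromide
Product: 3 6-hydroxy-6-methylhept-1-yn-3-one
Conditions: THF, −78 to −30 °C; aq NH4Cl
Reagents that add atoms: none
Why: Acylation of an alkynyl Grignard reagent by a lactone (ring-opening addition); at low temperature the lactone takes up one equivalent only, so the γ-hydroxy ynone is obtained without over-addition.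

Step 2
Reactants: 3 6-hydroxy-6-methylhept-1-yn-3-one; 4 1,2-dimethylcyclopentene
Product: 9 (3aR,7aS)-6-(2-hydroxy-2-methylpropyl)-3a,7a-dimethyl-1,2,3,3a,4,7a-hexahydro-5H-inden-5-one, via enaminone 5 (not isolated), via aminocyclobutane 6 (not isolated), via imino ketone 7 (not isolated), via keto aldehyde 8 (not isolated)
Conditions: 3,3-dimethylbutan-2-amine (20 mol %, the one antipode that gives 9), PhCO2H (20 mol %), H2O (2 equiv), 4 (5 equiv), MeCN, 0 °C, hν (310 nm), 3 added over 10 h; then 40 °C, dark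
Reagents that add atoms: none
Why: Proposed new method: the primary amine (CC(N)C(C)(C)C) adds to the ynone to give the N–H-chelated (Z)-enaminone 5, the nitrogen analogue of a de Mayo enol and the main absorber at 310 nm; A(1,3) strain fixes the N-substituent so that tert-butyl screens one face, alkene 4 adds to the open face in a [2+2] photocycloaddition with the amino and acyl groups exo (6), which sets both quaternary centres cis; retro-Mannich opening gives imine 7, hydrolysis returns the amine and gives keto aldehyde 8, and amine/acid-mediated aldol condensation onto the non-enolisable aldehyde closes the cyclohexenone; slow addition keeps free ynone low (no Bohlmann–Rahtz-type consumption of the enaminone); closest known reaction types are the de Mayo reaction and the vinylogous-amide photocycloaddition/retro-Mannich sequence, neither catalytic in amine nor enantioselective.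

Step 3
Reactants: 9 (3aR,7aS)-6-(2-hydroxy-2-methylpropyl)-3a,7a-dimethyl-1,2,3,3a,4,7a-hexahydro-5H-inden-5-one
Product: 11 (3aR,6S,7S,7aR)-7-hydroxy-6-(2-hydroxy-2-methylpropyl)-3a,7a-dimethyloctahydro-5H-inden-5-one, via boryl ketone 10 (not isolated)
Conditions: B2pin2, CuCl (5 mol %), QuinoxP* (6 mol %) of the required handedness, NaOt-Bu (10 mol %), MeOH, THF, rt; then NaBO3·4H2O, THF/H2O, rt
Reagents that add atoms: bis(pinacolato)diboron, CC1(C)OB(OC1(C)C)B1OC(C)(C)C(C)(C)O1 (boron of 10 only); sodium perborate, [Na+].[O-]OB=O (hydroxyl oxygen of 11)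
Why: Copper–boryl conjugate addition (β-borylation) followed by stereoretentive C–B oxidation; the ligand-controlled catalyst delivers boron to C7 on the face opposite the angular methyls, and base equilibration of the α-centre C6 places the side chain trans to the new oxygen (both equatorial), an arrangement that is used in step 7.

Step 4
Reactants: 12 4-methoxy-2-methylphenol; 13 1-bromo-3-methylbut-2-ene
Product: 15 tert-butyl[4-methoxy-2-methyl-6-(3-methylbut-2-en-1-yl)phenoxy]dimethylsilane, via prenylphenol 14 (not isolated)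
Conditions: NaH, toluene, 0 °C; 13, rt; then TBSCl, imidazole, DMF, 40 °C
Reagents that add atoms: tert-butyldimethylsilyl chloride, CC(C)(C)[Si](C)(C)Cl
Why: ortho-C-Alkylation of a sodium phenoxide in a non-polar solvent (only one ortho position is free) followed by silylation of the hindered phenol in the same pot; no stereocentre is formed.

Step 5
Reactants: 15 tert-butyl[4-methoxy-2-methyl-6-(3-methylbut-2-en-1-yl)phenoxy]dimethylsilane
Product: 16 (2E)-4-{2-[(tert-butyldimethylsilyl)oxy]-5-methoxy-3-methylphenyl}-2-methylbut-2-en-1-ol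
Conditions: SeO2 (0.3 equiv), t-BuOOH, salicylic acid (cat.), CH2Cl2, rt
Reagents that add atoms: selenium dioxide, O=[Se]=O (oxygen donor, re-oxidised by tert-butyl hydroperoxide, CC(C)(C)OO)
Why: Riley/Sharpless allylic oxidation (ene reaction then [2,3]-sigmatropic shift) attacks the (E)-methyl of the prenyl group selectively and gives the (E)-allylic alcohol.

Step 6
Reactants: 16 (2E)-4-{2-[(tert-butyldimethylsilyl)oxy]-5-methoxy-3-methylphenyl}-2-methylbut-2-en-1-ol
Product: 17 tert-butyl{2-[(2E)-4-chloro-3-methylbut-2-en-1-yl]-4-methoxy-6-methylphenoxy}dimethylsilane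
Conditions: NCS, Me2S, CH2Cl2, −20 to 0 °C
Reagents that add atoms: N-chlorosuccinimide, O=C1CCC(=O)N1Cl
Why: Corey–Kim-type chlorination (alkoxysulfonium activation, SN2 by chloride) converts a primary allylic alcohol to the chloride without allylic transposition or loss of E geometry.

Step 7
Reactants: 11 (3aR,6S,7S,7aR)-7-hydroxy-6-(2-hydroxy-2-methylpropyl)-3a,7a-dimethyloctahydro-5H-inden-5-one; 17 tert-butyl{2-[(2E)-4-chloro-3-methylbut-2-en-1-yl]-4-methoxy-6-methylphenoxy}dimethylsilane
Product: 19 (3aR,4S,5S,6R,7aR)-6-[(2E)-4-{2-[(tert-butyldimethylsilyl)oxy]-5-methoxy-3-methylphenyl}-2-methylbut-2-en-1-yl]-5-(2-hydroxy-2-methylpropyl)-3a,7a-dimethyloctahydro-1H-indene-4,6-diol, via allylbarium chloride 18 (not isolated)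
Conditions: BaI2, Li, biphenyl, THF, rt; 17 (3.3 equiv), −78 °C; 11, THF, −78 °C; aq NH4Cl
Reagents that add atoms: none
Why: Yamamoto allylbarium addition: allylbarium reagents made at −78 °C keep their E geometry and add to ketones at the α-carbon (linear product), two further equivalents serving as base for the two hydroxyls (returned as 15); the ketone reacts as the chair with the C6 side chain and the C7 alkoxide equatorial, in which the axial angular methyl on the ring-fusion carbon 1,3 to the carbonyl blocks axial attack, so the allyl group enters equatorially and the new hydroxyl is axial, cis to the angular methyls.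

Step 8
Reactants: 19 (3aR,4S,5S,6R,7aR)-6-[(2E)-4-{2-[(tert-butyldimethylsilyl)oxy]-5-methoxy-3-methylphenyl}-2-methylbut-2-en-1-yl]-5-(2-hydroxy-2-methylpropyl)-3a,7a-dimethyloctahydro-1H-indene-4,6-diol
Product: 20 (3aR,5R,6R,7aR)-6-[(2E)-4-{2-[(tert-butyldimethylsilyl)oxy]-5-methoxy-3-methylphenyl}-2-methylbut-2-en-1-yl]-6-hydroxy-5-(2-hydroxy-2-methylpropyl)-3a,7a-dimethyloctahydro-4H-inden-4-one
Conditions: Dess–Martin periodinane, pyridine, CH2Cl2, 0 °C to rt
Reagents that add atoms: none
Why: Dess–Martin oxidation of the only secondary alcohol (tertiary alcohols are inert) gives the β-hydroxy ketone; C5, now α to the ketone, already holds its side chain equatorial and trans to the C6 side chain, the thermodynamic arrangement.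

Step 9
Reactants: 20 (3aR,5R,6R,7aR)-6-[(2E)-4-{2-[(tert-butyldimethylsilyl)oxy]-5-methoxy-3-methylphenyl}-2-methylbut-2-en-1-yl]-6-hydroxy-5-(2-hydroxy-2-methylpropyl)-3a,7a-dimethyloctahydro-4H-inden-4-one
Product: 21 (3aR,5R,6R,7aR)-6-hydroxy-6-[(2E)-4-(2-hydroxy-5-methoxy-3-methylphenyl)-2-methylbut-2-en-1-yl]-5-(2-hydroxy-2-methylpropyl)-3a,7a-dimethyloctahydro-4H-inden-4-one
Conditions: TBAF, AcOH, THF, 0 °C
Reagents that add atoms: none
Why: Fluoride cleavage of the aryl silyl ether, buffered with acetic acid so that the β-hydroxy ketone does not undergo retro-aldol cleavage.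

## Compound list

1 | 5,5-dimethyloxolan-2-one (γ,γ-dimethyl-γ-butyrolactone) | CC1(C)CCC(=O)O1 | starting material
2 | ethynylmagnesium bromide | C#C[Mg]Br | starting material
3 | 6-hydroxy-6-methylhept-1-yn-3-one | C#CC(=O)CCC(C)(C)O | intermediate
4 | 1,2-dimethylcyclopentene | CC1=C(C)CCC1 | starting material
5 | (1Z)-1-[(3,3-dimethylbutan-2-yl)amino]-6-hydroxy-6-methylhept-1-en-3-one (one enantiomer; the amine's stereocentre is left unspecified in the SMILES of 5–7 and of the free amine) | CC(C)(O)CCC(=O)/C=C\NC(C)C(C)(C)C | intermediate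
6 | 4-hydroxy-4-methyl-1-{cis-fused 1,5-dimethyl-7-[(3,3-dimethylbutan-2-yl)amino]bicyclo[3.2.0]heptan-6-yl}pentan-1-one, amino and acyl groups exo (cis to the bridgehead methyls) | CC(C)(O)CCC(=O)[C@@H]1[C@@]2(C)CCC[C@@]2(C)[C@@H]1NC(C)C(C)(C)C | intermediate
7 | (E)-imine of aldehyde 8 with 3,3-dimethylbutan-2-amine | CC(C)(O)CCC(=O)C[C@@]1(C)CCC[C@@]1(C)/C=N/C(C)C(C)(C)C | intermediate
8 | (1R,2R)-2-(5-hydroxy-5-methyl-2-oxohexyl)-1,2-dimethylcyclopentane-1-carbaldehyde | CC(C)(O)CCC(=O)C[C@@]1(C)CCC[C@@]1(C)C=O | intermediate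
9 | (3aR,7aS)-6-(2-hydroxy-2-methylpropyl)-3a,7a-dimethyl-1,2,3,3a,4,7a-hexahydro-5H-inden-5-one | O=C1C[C@@]2(C)CCC[C@@]2(C)C=C1CC(C)(C)O | intermediate
10 | 7-(4,4,5,5-tetramethyl-1,3,2-dioxaborolan-2-yl) analogue of 11 (boron in place of the C7 hydroxyl, same configuration) | O=C1C[C@@]2(C)CCC[C@@]2(C)[C@@H](B3OC(C)(C)C(C)(C)O3)[C@@H]1CC(C)(C)O | intermediate
11 | (3aR,6S,7S,7aR)-7-hydroxy-6-(2-hydroxy-2-methylpropyl)-3a,7a-dimethyloctahydro-5H-inden-5-one | O=C1C[C@@]2(C)CCC[C@@]2(C)[C@@H](O)[C@@H]1CC(C)(C)O | intermediate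
12 | 4-methoxy-2-methylphenol | COc1ccc(O)c(C)c1 | starting material
13 | 1-bromo-3-methylbut-2-ene (prenyl bromide) | CC(C)=CCBr | starting material
14 | 4-methoxy-2-methyl-6-(3-methylbut-2-en-1-yl)phenol | COc1cc(C)c(O)c(CC=C(C)C)c1 | intermediate
15 | tert-butyl[4-methoxy-2-methyl-6-(3-methylbut-2-en-1-yl)phenoxy]dimethylsilane | COc1cc(C)c(O[Si](C)(C)C(C)(C)C)c(CC=C(C)C)c1 | intermediate
16 | (2E)-4-{2-[(tert-butyldimethylsilyl)oxy]-5-methoxy-3-methylphenyl}-2-methylbut-2-en-1-ol | COc1cc(C)c(O[Si](C)(C)C(C)(C)C)c(C/C=C(\C)CO)c1 | intermediate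
17 | tert-butyl{2-[(2E)-4-chloro-3-methylbut-2-en-1-yl]-4-methoxy-6-methylphenoxy}dimethylsilane | COc1cc(C)c(O[Si](C)(C)C(C)(C)C)c(C/C=C(\C)CCl)c1 | intermediate
18 | (E)-allylbarium chloride derived from 17 (barium on the former CH2Cl carbon) | COc1cc(C)c(O[Si](C)(C)C(C)(C)C)c(C/C=C(\C)C[Ba]Cl)c1 | intermediate
19 | (3aR,4S,5S,6R,7aR)-6-[(2E)-4-{2-[(tert-butyldimethylsilyl)oxy]-5-methoxy-3-methylphenyl}-2-methylbut-2-en-1-yl]-5-(2-hydroxy-2-methylpropyl)-3a,7a-dimethyloctahydro-1H-indene-4,6-diol | COc1cc(C)c(O[Si](C)(C)C(C)(C)C)c(C/C=C(\C)C[C@@]2(O)C[C@@]3(C)CCC[C@@]3(C)[C@@H](O)[C@@H]2CC(C)(C)O)c1 | intermediate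
20 | (3aR,5R,6R,7aR)-6-[(2E)-4-{2-[(tert-butyldimethylsilyl)oxy]-5-methoxy-3-methylphenyl}-2-methylbut-2-en-1-yl]-6-hydroxy-5-(2-hydroxy-2-methylpropyl)-3a,7a-dimethyloctahydro-4H-inden-4-one | COc1cc(C)c(O[Si](C)(C)C(C)(C)C)c(C/C=C(\C)C[C@@]2(O)C[C@@]3(C)CCC[C@@]3(C)C(=O)[C@@H]2CC(C)(C)O)c1 | intermediate
21 | (3aR,5R,6R,7aR)-6-hydroxy-6-[(2E)-4-(2-hydroxy-5-methoxy-3-methylphenyl)-2-methylbut-2-en-1-yl]-5-(2-hydroxy-2-methylpropyl)-3a,7a-dimethyloctahydro-4H-inden-4-one | COc1cc(C)c(O)c(C/C=C(\C)C[C@@]2(O)C[C@@]3(C)CCC[C@@]3(C)C(=O)[C@@H]2CC(C)(C)O)c1 | target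

## Step count and risks

Total steps: 9. Longest linear sequence: 6 (steps 1, 2, 3, 7, 8, 9; the arene branch 4, 5, 6, 7, 8, 9 is equally long).

**Step 2 (new amine-catalysed photo-annulation).** The risks are three: whether a secondary enaminone adds to an unactivated tetrasubstituted alkene at all; whether the amine turns over; and the enantioselectivity. The last needs both face control by the amine and an exo orientation of the alkene, because an endo adduct on the same face gives the opposite enantiomer of 9.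
Fallback, known chemistry; sets out from 3 and 4, comes back at 11. Ynone 3 is hydrated with aqueous NaOH and carefully acidified to the hydroxymethylene ketone F1. F1 is irradiated at once with 4 in the classical de Mayo reaction: the [2+2] adduct F2 opens by retro-aldol to the racemic keto aldehyde F3, and K2CO3 in methanol closes it to the racemic enone F4. F4 then enters the ligand-controlled borylation/oxidation of step 3 as a divergent reaction on a racemic mixture. The (3aR,7aS) half gives 10 and then 11; the mirror-image half gives the boronate F5 and then the hydroxy ketone F6, a diastereomer of 11 that is removed by chromatography (yield ceiling 50 %).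

**Step 3 (β-borylation of a hindered enone).** The β-carbon is next to a quaternary centre and the α-carbon is substituted, so the addition may be slow. Its facial sense matters, because the C7 oxygen and the C6 side chain steer step 7.

**Step 7 (allylbarium addition).** The risks are α- versus γ-attack, enolisation or retro-aldol of the substrate, and the facial selectivity at the new carbinol, which rests on a conformational argument only.
Fallback; sets out from 11 and 12, comes back at 19. Ketone 11 is propargylated with allenylboronic acid pinacol ester under 3,3'-dibromo-BINOL catalysis, which puts the new carbinol centre under catalyst control and gives the homopropargylic alcohol F7. Phenol 12 is hydroxymethylated (aqueous formaldehyde, NaOH) to the saligenin F8, silylated twice (TBSCl, imidazole) to the bis-silyl ether F9, and the benzylic silyl ether is exchanged for bromide (Ph3PBr2) to give the benzylic bromide F10. Carboalumination of F7 (Me3Al, Cp2ZrCl2 cat.) gives the (E)-alkenylalane F11, which is coupled with F10 (Pd(PPh3)4 cat.) to 19. syn-Carbometalation fixes the E geometry and no α/γ question arises.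

## Further compounds

F1 | step 2 | (1Z)-1,6-dihydroxy-6-methylhept-1-en-3-one (enol of 6-hydroxy-6-methyl-3-oxoheptanal) | CC(C)(O)CCC(=O)/C=C\O
F2 | step 2 | racemic 4-hydroxy-1-(7-hydroxy-1,5-dimethylbicyclo[3.2.0]heptan-6-yl)-4-methylpentan-1-one (cis-fused de Mayo cyclobutanol) | CC(C)(O)CCC(=O)C1C(O)C2(C)CCCC12C
F3 | step 2 | racemic cis-2-(5-hydroxy-5-methyl-2-oxohexyl)-1,2-dimethylcyclopentane-1-carbaldehyde | CC(C)(O)CCC(=O)CC1(C)CCCC1(C)C=O
F4 | step 2 | racemic cis-6-(2-hydroxy-2-methylpropyl)-3a,7a-dimethyl-1,2,3,3a,4,7a-hexahydro-5H-inden-5-one | CC(C)(O)CC1=CC2(C)CCCC2(C)CC1=O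
F5 | step 2 | (3aS,7aR)-ring-fusion diastereomer of boronate 10 (from the mirror-image enone) | O=C1C[C@]2(C)CCC[C@]2(C)[C@@H](B3OC(C)(C)C(C)(C)O3)[C@@H]1CC(C)(C)O
F6 | step 2 | (3aS,6S,7S,7aS)-7-hydroxy-6-(2-hydroxy-2-methylpropyl)-3a,7a-dimethyloctahydro-5H-inden-5-one | O=C1C[C@]2(C)CCC[C@]2(C)[C@@H](O)[C@@H]1CC(C)(C)O
F7 | step 7 | (3aR,4S,5S,6R,7aR)-5-(2-hydroxy-2-methylpropyl)-3a,7a-dimethyl-6-(prop-2-yn-1-yl)octahydro-1H-indene-4,6-diol | C#CC[C@@]1(O)C[C@@]2(C)CCC[C@@]2(C)[C@@H](O)[C@@H]1CC(C)(C)O
F8 | step 7 | 2-(hydroxymethyl)-4-methoxy-6-methylphenol | COc1cc(C)c(O)c(CO)c1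
F9 | step 7 | tert-butyl[2-({[tert-butyl(dimethyl)silyl]oxy}methyl)-4-methoxy-6-methylphenoxy]dimethylsilane | COc1cc(C)c(O[Si](C)(C)C(C)(C)C)c(CO[Si](C)(C)C(C)(C)C)c1
F10 | step 7 | [2-(bromomethyl)-4-methoxy-6-methylphenoxy](tert-butyl)dimethylsilane | COc1cc(C)c(O[Si](C)(C)C(C)(C)C)c(CBr)c1
F11 | step 7 | (E)-alkenyl(dimethyl)alane from F7 (hydroxyls drawn free, present as aluminium alkoxides) | C[Al](C)/C=C(\C)C[C@@]1(O)C[C@@]2(C)CCC[C@@]2(C)[C@@H](O)[C@@H]1CC(C)(C)O
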